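**Retrosynthetic overview**

1. Crotobarin ⇐ 14-hydroxy lactone 20 (C17 acetate still on C16) by acetylation at C14 and loss of acetic acid across C16–C17.
2. 20 ⇐ bicyclic enone acid aldehyde 16 by one cascade: the C3 carboxyl oxygen adds to C9 (δ-lactone), and the enol ether so formed adds through C8 to the C14 aldehyde. This C8–C14 bond closes the ring C8–C9–C11–C12–C13–C14 of the bicyclo[2.2.2]octane.
3. Enabling feature: C8 is the α-carbon of the C15 ketone, and both of its neighbours in that ring carry a β-oxygen (C9 the lactone oxygen, C14 the acetoxy group). The tetrasubstituted enone C15(=O)–C8=C9 of a ring B/ring C′ octalone can therefore take up O at C9 and an aldehyde carbon at C8.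
4. 16 ⇐ Diels–Alder reaction of the exocyclic silyloxy diene 6 (on ring B) with enal 9, which builds ring C′, sets C12 and brings in C12–C14, C16 and C17. 6 ⇐ ketone 3 ⇐ 2-methylcyclohex-2-en-1-one by asymmetric conjugate addition and allylation (C5, C10).
5. Ring order: ring B (starting material) → ring C′ (step 7) → δ-lactone, then the C8–C9–C11–C12–C13–C14 ring (both in step 13, in this order).

Key step: step 13

Remark on numbering: atisane numbers are used (C1–C3 lactone chain, C4 isopropenyl carbon, C5–C10 ring B, C20 methyl on C10, C8 and C12 bridgeheads, C15 ketone, C16/C17 methylene unit; ring C′ = C8, C9, C11, C12, C16, C15).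
Remark on stereochemistry: the SMILES places the C14 acetoxy group on the side of the C15–C16 bridge, the lactone oxygen on C9 anti to C14 across C8–C9, and the C13–C14 bridge on the ring B face that carries the C20 methyl. The route is planned for this.
Assumption: tert-butyl(but-3-en-1-yloxy)dimethylsilane (7) is taken as commercial. The ligand enantiomer in step 1 is the one that gives (S)-2.

Step 1
Reactants: 1 2-methylcyclohex-2-en-1-one
Product: 2 (S)-trimethyl{[2-methyl-3-(prop-1-en-2-yl)cyclohex-1-en-1-yl]oxy}silane
Conditions: CH2=C(CH3)MgBr, Cu(OTf)2 (3 mol%), chiral imidazolinium salt (N-heterocyclic carbene precursor, 4 mol%), Et2O, −30 °C; then TMSCl, Et3N, −30 °C → rt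
Reagents that add atoms: isopropenylmagnesium bromide, CC(=C)[Mg]Br; chlorotrimethylsilane, C[Si](C)(C)Cl
Why: Copper-catalysed asymmetric conjugate addition of a Grignard reagent to an α-substituted cyclohexenone with silyl trapping of the magnesium enolate; the chiral carbene ligand on copper selects the enone face and so sets C5, and trapping fixes the enolate regiochemistry for step 2.

Step 2
Reactants: 2 (S)-silyl enol ether
Product: 3 (2S,3S)-2-allyl-2-methyl-3-(prop-1-en-2-yl)cyclohexan-1-one
Conditions: MeLi, THF, 0 °C; then allyl bromide, HMPA, −78 → 0 °C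
Reagents that add atoms: allyl bromide, C=CCBr
Why: Methyllithium cleavage of the silyl enol ether gives the regiodefined tetrasubstituted lithium enolate, which is C-allylated anti to the neighbouring isopropenyl group (enolate alkylation, substrate control), so the quaternary C10 is set with the C20 methyl cis to isopropenyl.

Step 3
Reactants: 3 ketone
Product: 4 (2S,3S,6Z)-2-allyl-6-(hydroxymethylene)-2-methyl-3-(prop-1-en-2-yl)cyclohexan-1-one
Conditions: NaH, HCO2Et, EtOH (cat.), THF, 0 °C → rt; aq. HCl work-up
Reagents that add atoms: ethyl formate, CCOC=O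
Why: Crossed Claisen condensation (α-formylation); C8 is the only enolisable position because C10 is quaternary, and the product is held as the chelated hydroxymethylene ketone.

Step 4
Reactants: 4 hydroxymethylene ketone
Product: 5 (2S,3S,6E)-2-allyl-6-{[(tert-butyldimethylsilyl)oxy]methylene}-2-methyl-3-(prop-1-en-2-yl)cyclohexan-1-one
Conditions: TBSCl, Et3N, DMAP (cat.), CH2Cl2, 0 °C → rt
Reagents that add atoms: tert-butyldimethylsilyl chloride, CC(C)(C)[Si](C)(C)Cl
Why: O-silylation of the vinylogous acid gives the vinylogous silyl ester, expected as the less hindered (E)-isomer with the silyloxy group anti to the carbonyl group.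

Step 5
Reactants: 5 silyloxymethylene ketone
Product: 6 tert-butyl{[(E)-[(3S,4S)-3-allyl-3-methyl-2-methylene-4-(prop-1-en-2-yl)cyclohexylidene]methyl]oxy}dimethylsilane
Conditions: Cp2TiMe2 (3 equiv), toluene, 70 °C, dark
Reagents that add atoms: dimethyltitanocene Cp2TiMe2, [CH3-].[CH3-].[Ti+4].c1cc[cH-]c1.c1cc[cH-]c1
Why: Petasis methylenation; Cp2Ti=CH2 formed on heating is a non-basic methylene donor that should accept hindered, enolisable and conjugated ketones and spare silyl enol ethers, and no ester is present to compete.

Step 6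
Reactants: 7 tert-butyl(but-3-en-1-yloxy)dimethylsilane; 8 (E)-but-2-enal
Product: 9 (E)-5-[(tert-butyldimethylsilyl)oxy]pent-2-enal
Conditions: second-generation Hoveyda–Grubbs catalyst (3 mol%), 8 (3 equiv), CH2Cl2, 40 °C
Reagents that add atoms: none
Why: Olefin cross metathesis of a terminal alkene with an electron-poor partner; the (E)-enal should form under thermodynamic control.

Step 7
Reactants: 6 silyloxy diene; 9 enal
Product: 11 cycloadduct alcohol (C17–OH), via cycloadduct aldehyde 10 (not isolated)
Conditions: toluene, BHT (cat.), 110 °C, sealed tube; then NaBH4, MeOH/THF, −20 °C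
Reagents that add atoms: none
Why: Diels–Alder reaction of an s-cis-locked 1-silyloxy diene with a β-substituted enal: the oxygen donor directs the formyl-bearing carbon to C15 ("ortho" adduct); the enal should add endo on the diene face anti to the axial C20 methyl, which puts the C12 side chain (the exo substituent) on the C20 face; NaBH4 reduction in the same flask removes the elimination-prone β-silyloxy aldehyde.

Step 8
Reactants: 11 cycloadduct alcohol
Product: 12 C17 acetate
Conditions: Ac2O, pyridine, DMAP (cat.), CH2Cl2, 0 °C
Reagents that add atoms: acetic anhydride, CC(=O)OC(C)=O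
Why: Acylation of the only free alcohol; the acetate masks C17–O through the oxidations and is the leaving group of the last step.

Step 9
Reactants: 12 C17 acetate
Product: 13 primary alcohol at C3
Conditions: catecholborane, RhCl(PPh3)3 (2 mol%), THF, rt; then NaBO3·4H2O, THF/H2O, rt
Reagents that add atoms: sodium perborate, [Na+].[O-]OB=O
Why: Rhodium-catalysed anti-Markovnikov hydroboration should take the monosubstituted allyl alkene in preference to the 1,1-disubstituted isopropenyl group and the tetrasubstituted C8=C9 bond, and perborate oxidation spares the acetate.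

Step 10
Reactants: 13 primary alcohol
Product: 14 carboxylic acid at C3
Conditions: TEMPO (20 mol%), PhI(OAc)2 (2.5 equiv), MeCN/H2O, rt
Reagents that add atoms: water, O
Why: Oxoammonium oxidation of the primary alcohol through the aldehyde hydrate to the acid, which leaves alkenes, silyl ethers and the acetate untouched.

Step 11
Reactants: 14 bis-silyl ether acid
Product: 15 diol acid (C15–OH and C14–OH free)
Conditions: HF·pyridine, pyridine, THF, 0 °C → rt
Reagents that add atoms: none
Why: Fluoride cleavage of both silyl ethers under buffered conditions that should leave the acetate, the acid and the alkenes intact.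

Step 12
Reactants: 15 diol acid
Product: 16 enone aldehyde acid
Conditions: Dess–Martin periodinane (3 equiv), CH2Cl2, 0 °C → rt
Reagents that add atoms: none
Why: Dess–Martin oxidation of the allylic secondary and the primary alcohol in one operation gives the C15 enone and the C14 aldehyde under non-basic conditions, so the β-acetoxy ketone should not eliminate.

Step 13
Reactants: 16 enone aldehyde acid
Product: 20 14-hydroxy lactone (17-acetoxy-16,17-dihydro-14-O-deacetylcrotobarin), via silyl ester 17 (not isolated), via lactone silyl enol ether 18 (not isolated), via aldol silyl ether 19 (not isolated)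
Conditions: TMSOTf (2.2 equiv), 2,6-di-tert-butyl-4-methylpyridine (1.5 equiv), CH2Cl2 (0.01 M), −78 → −30 °C; then 1 M HCl, THF, 0 °C
Reagents that add atoms: none
Why: Proposed new method: TMSOTf first converts the acid into its silyl ester 17 and then silylates the enone oxygen, whereupon the ester carbonyl oxygen adds to the β-carbon C9 (6-exo conjugate lactonisation with transfer of the silyl group from the carboxyl group to O15) to give the δ-lactone as its regiodefined C8=C15 silyl enol ether 18, which adds through C8 to the TMSOTf-activated C14 aldehyde (intramolecular Mukaiyama aldol, 6-(enolexo)-exo-trig) and so closes the C8–C9–C11–C12–C13–C14 ring of the bicyclo[2.2.2]octane after the lactone. The closest known reaction types are the Lewis-acid-mediated hetero-Michael/aldol tandem of enones (halo-aldol and chalcogeno-Baylis–Hillman reactions), the acid-catalysed conjugate lactonisation of enone acids, the TMSOTf-catalysed Mukaiyama aldol reaction and the aldol closure of 3-oxocyclohexaneacetaldehydes to 6-hydroxybicyclo[2.2.2]octan-2-ones; new is their union with a carboxyl oxygen as the triggering nucleophile. C9 is set by axial attack of the tethered oxygen on the ring B face anti to the axial C20 methyl, the only face the equatorial C10 propanoate chain can reach (cis-fused lactone). C8 is set because the C12 acetaldehyde arm, placed on the C20 face in step 7, can reach C8 only there, so O and C14 add anti across C8=C9; C14 should carry its oxygen on the side of the C15 bridge, away from the quaternary C10, which is also the less strained epimer. The step needs reaction at C8 and not at C16, and it must avoid β-elimination of the C9 acyloxy group: the first is secured because the enol ether is born by conjugate addition and never by deprotonation, the second because no free enolate or amine base is present (the hindered pyridine only takes up TfOH) and because reversion of 18 merely returns 17. Once the aldol has taken place C8 is quaternary and the β-acyloxy ketone can no longer eliminate; acidic work-up cleaves the silyl ether 19.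

Step 14
Reactants: 20 14-hydroxy lactone
Product: 22 crotobarin, via diacetate 21 (not isolated)
Conditions: Ac2O, DMAP, Et3N, CH2Cl2, 0 °C → rt; then DBU, 0 °C
Reagents that add atoms: acetic anhydride, CC(=O)OC(C)=O
Why: DMAP-catalysed acetylation of the hindered C14 alcohol, then E1cB loss of acetic acid from the β-acetoxy ketone; C16–H is the only acidic α-hydrogen (C8 is quaternary) and the double bond can form only toward C17 because C12 is a bridgehead, which gives the exocyclic enone.

**Compound list**

1 | 2-methylcyclohex-2-en-1-one | CC1=CCCCC1=O | starting material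
2 | (S)-trimethyl{[2-methyl-3-(prop-1-en-2-yl)cyclohex-1-en-1-yl]oxy}silane | C[Si](C)(C)OC1=C(C)[C@H](C(=C)C)CCC1 | intermediate
3 | (2S,3S)-2-allyl-2-methyl-3-(prop-1-en-2-yl)cyclohexan-1-one | O=C1CCC[C@@H](C(=C)C)[C@]1(C)CC=C | intermediate
4 | (2S,3S,6Z)-2-allyl-6-(hydroxymethylene)-2-methyl-3-(prop-1-en-2-yl)cyclohexan-1-one | O=C1/C(=C\O)CC[C@@H](C(=C)C)[C@]1(C)CC=C | intermediate
5 | (2S,3S,6E)-2-allyl-6-{[(tert-butyldimethylsilyl)oxy]methylene}-2-methyl-3-(prop-1-en-2-yl)cyclohexan-1-one | O=C1/C(=C/O[Si](C)(C)C(C)(C)C)CC[C@@H](C(=C)C)[C@]1(C)CC=C | intermediate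
6 | tert-butyl{[(E)-[(3S,4S)-3-allyl-3-methyl-2-methylene-4-(prop-1-en-2-yl)cyclohexylidene]methyl]oxy}dimethylsilane (diene C15=C8–C9=C11) | C=C1/C(=C/O[Si](C)(C)C(C)(C)C)CC[C@@H](C(=C)C)[C@]1(C)CC=C | intermediate
7 | tert-butyl(but-3-en-1-yloxy)dimethylsilane | C=CCCO[Si](C)(C)C(C)(C)C | starting material
8 | (E)-but-2-enal | C/C=C/C=O | starting material
9 | (E)-5-[(tert-butyldimethylsilyl)oxy]pent-2-enal | O=C/C=C/CCO[Si](C)(C)C(C)(C)C | intermediate
10 | cycloadduct aldehyde: ring B/ring C′ bicycle with C8=C9, C15–OTBS, C16–CHO and C12–CH2CH2OTBS; C12 side chain on the C20 face, C15–O and C16–CHO on the opposite face; allyl and C20 methyl on C10, isopropenyl on C5 as in 3 | O=C[C@@H]1[C@H](O[Si](C)(C)C(C)(C)C)C2=C(C[C@H]1CCO[Si](C)(C)C(C)(C)C)[C@@](C)(CC=C)[C@H](C(=C)C)CC2 | intermediate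
11 | cycloadduct alcohol: as 10 with C17H2OH in place of CHO | OC[C@@H]1[C@H](O[Si](C)(C)C(C)(C)C)C2=C(C[C@H]1CCO[Si](C)(C)C(C)(C)C)[C@@](C)(CC=C)[C@H](C(=C)C)CC2 | intermediate
12 | C17 acetate of 11 | CC(=O)OC[C@@H]1[C@H](O[Si](C)(C)C(C)(C)C)C2=C(C[C@H]1CCO[Si](C)(C)C(C)(C)C)[C@@](C)(CC=C)[C@H](C(=C)C)CC2 | intermediate
13 | primary alcohol: as 12 with 3-hydroxypropyl on C10 in place of allyl | CC(=O)OC[C@@H]1[C@H](O[Si](C)(C)C(C)(C)C)C2=C(C[C@H]1CCO[Si](C)(C)C(C)(C)C)[C@@](C)(CCCO)[C@H](C(=C)C)CC2 | intermediate
14 | carboxylic acid: as 13 with 2-carboxyethyl on C10 | CC(=O)OC[C@@H]1[C@H](O[Si](C)(C)C(C)(C)C)C2=C(C[C@H]1CCO[Si](C)(C)C(C)(C)C)[C@@](C)(CCC(=O)O)[C@H](C(=C)C)CC2 | intermediate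
15 | diol acid: as 14 with free C15–OH and C14–OH | CC(=O)OC[C@@H]1[C@H](O)C2=C(C[C@H]1CCO)[C@@](C)(CCC(=O)O)[C@H](C(=C)C)CC2 | intermediate
16 | enone aldehyde acid: C15(=O)–C8=C9 enone, C12–CH2CHO on the C20 face, C16–CH2OAc trans to it, 2-carboxyethyl on C10 | CC(=O)OC[C@@H]1C(=O)C2=C(C[C@H]1CC=O)[C@@](C)(CCC(=O)O)[C@H](C(=C)C)CC2 | intermediate
17 | trimethylsilyl ester of 16 | CC(=O)OC[C@@H]1C(=O)C2=C(C[C@H]1CC=O)[C@@](C)(CCC(=O)O[Si](C)(C)C)[C@H](C(=C)C)CC2 | intermediate
18 | lactone silyl enol ether: cis-fused C3→O–C9 δ-lactone, C8=C15–OTMS, C12–CH2CHO | CC(=O)OC[C@@H]1C(O[Si](C)(C)C)=C2CC[C@@H](C(=C)C)[C@]3(C)CCC(=O)O[C@]23C[C@H]1CC=O | intermediate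
19 | aldol silyl ether: crotobarin skeleton with C14–OTMS and C16(H)–CH2OAc | CC(=O)OC[C@@H]1C(=O)[C@]23CC[C@@H](C(=C)C)[C@]4(C)CCC(=O)O[C@@]42C[C@H]1C[C@@H]3O[Si](C)(C)C | intermediate
20 | 14-hydroxy lactone (17-acetoxy-16,17-dihydro-14-O-deacetylcrotobarin; C14–OH on the side of the C15 bridge) | CC(=O)OC[C@@H]1C(=O)[C@]23CC[C@@H](C(=C)C)[C@]4(C)CCC(=O)O[C@@]42C[C@H]1C[C@@H]3O | intermediate
21 | diacetate (17-acetoxy-16,17-dihydrocrotobarin) | CC(=O)OC[C@@H]1C(=O)[C@]23CC[C@@H](C(=C)C)[C@]4(C)CCC(=O)O[C@@]42C[C@H]1C[C@@H]3OC(C)=O | intermediate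
22 | crotobarin | C=C1C(=O)[C@]23CC[C@@H](C(=C)C)[C@]4(C)CCC(=O)O[C@@]42C[C@H]1C[C@@H]3OC(C)=O | target

**Step count and risks**

Total step count: 14. Longest linear sequence: 13 steps (1 → 22 through steps 1–5 and 7–14; step 6 is a one-step branch).

Steps most likely to fail:

Step 13 (key step). What may go wrong: the silyl-transfer conjugate lactonisation may be outrun by return to the enone or by enol ether formation toward C11, so that the aldol runs without the lactone or not at all. The fallback uses known reactions stepwise under Brønsted acid equilibration and sets out from 15. MnO2 in CH2Cl2 oxidises only the allylic C15 alcohol and gives the enone acid alcohol F1. Camphorsulfonic acid in toluene effects the acid-catalysed conjugate lactonisation known for enone acids and gives the lactone ketone alcohol F2, with C8–H on the C20 face (trans B/C′ fusion). Dess–Martin periodinane gives the lactone keto aldehyde F3. Aqueous HCl in THF then brings about the acid-catalysed enol aldol known for 3-oxocyclohexaneacetaldehydes; the lactone is closed before the carbocycle and only enol, not enolate, chemistry is used. The fallback comes back to the route at 20.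

Step 7. What may go wrong: loss of facial or endo/exo control in the thermal cycloaddition, which would scramble C12 relative to C10. The fallback moves the control of C12 from the substrate to a catalyst with a two-point-binding dienophile and sets out from 6 and 7. Cross metathesis of 7 with commercial 3-acryloyloxazolidin-2-one (second-generation Hoveyda–Grubbs catalyst) gives the imide dienophile F4. The Diels–Alder reaction of 6 with F4 under [Cu((S,S)-t-Bu-box)](SbF6)2 (or its enantiomer, whichever gives the C12 configuration of 11) gives the imide cycloadduct F5. The catalyst selects the face of the β-carbon that bonds to C11, and this alone fixes C12, whatever the diene face. LiBH4 reduction of the imide gives the primary alcohol, and the fallback comes back at 11.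

Step 1. What may go wrong: poor enantioface discrimination with an sp2 Grignard reagent on an α-substituted enone. The fallback replaces 1 as the starting point by commercial cyclohex-2-en-1-one and sets the C5 centre by a rhodium-catalysed addition. [RhCl(cod)]2 with the BINAP enantiomer that gives the (R)-ketone and potassium isopropenyltrifluoroborate in toluene/H2O gives (R)-3-(prop-1-en-2-yl)cyclohexan-1-one F6. LiN(i-Pr)2/TMSCl gives the kinetic silyl enol ether F7, and Pd(OAc)2 (Saegusa–Ito oxidation) gives (R)-5-(prop-1-en-2-yl)cyclohex-2-en-1-one F8. LiN(i-Pr)2/MeI gives the trans 6-methyl enone F9, and LiN(i-Pr)2/allyl bromide gives the 6-allyl-6-methyl enone F10, the second electrophile entering anti to isopropenyl. Conjugate reduction with LiBH(s-Bu)3 then gives the saturated ketone, and the fallback comes back at 3.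

Further compounds

F1 | step 13 | enone acid alcohol (16 with C14H2OH in place of CHO) | CC(=O)OC[C@@H]1C(=O)C2=C(C[C@H]1CCO)[C@@](C)(CCC(=O)O)[C@H](C(=C)C)CC2
F2 | step 13 | lactone ketone alcohol (cis-fused δ-lactone on C9, C8–H on the C20 face, C14H2OH) | CC(=O)OC[C@@H]1C(=O)[C@@H]2CC[C@@H](C(=C)C)[C@]3(C)CCC(=O)O[C@]23C[C@H]1CCO
F3 | step 13 | lactone keto aldehyde | CC(=O)OC[C@@H]1C(=O)[C@@H]2CC[C@@H](C(=C)C)[C@]3(C)CCC(=O)O[C@]23C[C@H]1CC=O
F4 | step 7 | (E)-3-{5-[(tert-butyldimethylsilyl)oxy]pent-2-enoyl}oxazolidin-2-one | O=C(/C=C/CCO[Si](C)(C)C(C)(C)C)N1CCOC1=O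
F5 | step 7 | imide cycloadduct (10 with C17(=O)–oxazolidin-2-one in place of CHO) | O=C([C@@H]1[C@H](O[Si](C)(C)C(C)(C)C)C2=C(C[C@H]1CCO[Si](C)(C)C(C)(C)C)[C@@](C)(CC=C)[C@H](C(=C)C)CC2)N3CCOC3=O
F6 | step 1 | (R)-3-(prop-1-en-2-yl)cyclohexan-1-one | O=C1CCC[C@@H](C(=C)C)C1
F7 | step 1 | (R)-trimethyl{[5-(prop-1-en-2-yl)cyclohex-1-en-1-yl]oxy}silane | C[Si](C)(C)OC1=CCC[C@@H](C(=C)C)C1
F8 | step 1 | (R)-5-(prop-1-en-2-yl)cyclohex-2-en-1-one | O=C1C=CC[C@@H](C(=C)C)C1
F9 | step 1 | (5R,6S)-6-methyl-5-(prop-1-en-2-yl)cyclohex-2-en-1-one | O=C1C=CC[C@@H](C(=C)C)[C@@H]1C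
F10 | step 1 | (5S,6S)-6-allyl-6-methyl-5-(prop-1-en-2-yl)cyclohex-2-en-1-one | O=C1C=CC[C@@H](C(=C)C)[C@]1(C)CC=C
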